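# Proposed synthesis of 2,3,4,6-tetrabromo-1H-indole (CNP0151589.0)

## Structural features

The target 9 is an achiral 1H-indole, C8H3Br4N. A benzene ring (C3a, C4, C5, C6, C7, C7a) is fused along C3a–C7a to a pyrrole ring (N1, C2, C3, C3a, C7a), hydrogen remains only on N1, C5 and C7, and there is no stereocentre. Two bromines stand on the benzene ring at C4 and C6, meta to each other; electrophilic substitution of an indole does not reach this pattern, so it must come from a benzene precursor. The other two stand on adjacent pyrrole carbons, C2 next to N1 and C3 next to C3a, and C3–Br is pressed against C4–Br across the peri gap. The N–H 2,3-dibromopyrrole half is the fragile part: it is sensitive to acid, light and oxidants, and all four C–Br bonds are at risk from low-valent metals, organolithium reagents and reductants. The real difficulty is to close the pyrrole ring late, under neutral and non-reducing conditions, with C2–Br and the crowded C3–Br already accounted for and without exposing an indole to a brominating agent. The key step exploits the vicinal pair C2–Br/C3–Br beside N1: moving the C3 bromine back to C2 gives a geminal CBr2 group, the terminus of a 2,2-dibromoethenyl chain on C3a, while N1 becomes a nitrene on C7a. Closure of N1–C2 then gives a non-aromatic 2H-indole whose way back to a benzene ring is a 1,2-shift of bromine from C2 to C3, so the aromaticity of both rings pays for the peri strain.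

## Logic of the disconnections

The route in one sentence: loss of N2 from 6 closes N1–C2, and one bromine shifts from C2 to C3. This sentence does not describe the bromination of a preformed indole, which is the route most chemists would draw first.

**9 to 6 (through 8 and 7).**
- Bonds cut: N1–C2 is cut, and the C3–Br bond is returned to C2. N1–H goes back to C3–H in 8, and C3–Br goes back to C2 in 7.
- Reason: the two pyrrole bromines are neighbours, so they can descend from one CBr2 carbon.
- Gain: the whole pyrrole ring and both of its halogens collapse into an open-chain alkene and an azide. Compound 6 is 9 plus N2, and no halogenation of an indole remains.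
- Demand: the nitrene must be captured by the alkene terminus, and bromine must migrate within the molecule faster than it escapes to the medium.

**6 to 5.**
- Bond cut: the C2=C3 double bond.
- Reason: C2 and both pyrrole bromines can then arrive together in one C1 ylide.
- Gain: a tetrabromide is reduced to a dibromo aldehyde.
- Demand: the olefination must leave the aryl azide alone, so free phosphine is excluded.

**5 to 4.**
- Bond cut: the C7a–N bond.
- Reason: the formyl group that will become C3 stands ortho to this carbon and activates it for addition–elimination.
- Gain: nitrogen enters in one step at the oxidation level the key step needs, with no nitro reduction or diazotisation.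
- Demand: the leaving group at C7a must be displaced much faster than the two bromines, which are also ortho and para to the formyl group. A fluoride meets this demand.

**4 to 1 (through 3 and 2).**
- Bond cut: the C3a–C3 bond.
- Reason: 1 has a mirror plane and two equivalent C–H bonds, each flanked by fluorine and bromine. Metalation at either one fixes the C4/C6 bromine pattern and the position of nitrogen together.
- Gain: a purchasable trihalobenzene.
- Demand: deprotonation must occur beside fluorine and not between the two bromines, and 2 must be kept cold enough to avoid aryne formation and halogen migration.

## Other disconnections considered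

**Alternative 1:** the first idea that comes to mind.
- Cut: C2–Br and C3–Br.
- Forward key step: twofold electrophilic bromination of 4,6-dibromo-1H-indole A1 through 3,4,6-tribromo-1H-indole A2.
- Grounds for preferring the chosen plan:
  - A1 needs an indole synthesis about as long as the whole chosen route, and two halogenations follow it.
  - The first bromine must enter C3 intermolecularly, into the peri pocket beside C4–Br.
  - A2 is an acid-labile N–H 3-bromoindole that is formed together with HBr.
  - The second bromination passes through a 3,3-dibromoindolenine and competes with attack at C5 and C7 and with oxidation to oxindoles.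
  - Selectivity rests on relative rates. In the chosen plan the position of every bromine is fixed by connectivity.

**Alternative 2:**
- Cut: N1–C2 and C3–Br.
- Forward key step: 5-endo-dig bromoaminocyclisation of 3,5-dibromo-2-(bromoethynyl)aniline A3 with an external Br+ source.
- Grounds for preferring the chosen plan:
  - The free aniline of A3 offers its nitrogen and its ortho and para carbons to the same electrophile. An N-protecting group would be needed and would later have to be removed from a sensitive 2,3-dibromoindole.
  - The bromirenium ion must be opened by nitrogen at the carbon that already bears bromine, against the steric bias.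
  - A3 would be made by dehydrobromination of a gem-dibromoalkene, so one bromine is discarded and then bought back. This costs steps and atoms compared with simply moving it.

**Alternative 3:**
- Cut: C3–C3a.
- Forward sequence: 3,5-dibromoaniline A4 is converted into (E)-N-(3,5-dibromophenyl)-2-(hydroxyimino)acetamide A5. The key step is the Sandmeyer isatin closure to 4,6-dibromoisatin A6. Reduction to 4,6-dibromooxindole A7 follows, then deoxygenative bromination at C2 and electrophilic bromination at C3.
- Grounds for preferring the chosen plan:
  - The symmetry of A4 also secures the C4/C6 pattern. However, the closure is a Friedel–Crafts-type attack by a ring deactivated by two bromines, at a carbon ortho to one of them, in hot strong acid.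
  - Two oxygens are introduced only to be removed, which is a redox detour.
  - C2–Br and C3–Br still need two separate operations on an indole-type nucleus.
  - The sequence is at least two steps longer than the chosen one.

Key step: step 4

Assumption: the target is taken as the 1H tautomer drawn, and (dibromomethyl)triphenylphosphonium bromide is taken as a purchasable reagent.

## Route

Step 1
Reactants: 1 1,3-dibromo-5-fluorobenzene
Product: 4 2,4-dibromo-6-fluorobenzaldehyde, via (2,4-dibromo-6-fluorophenyl)lithium 2 (not isolated), via lithium hemiaminalate 3 (not isolated)
Conditions: LiN(iPr)2 (1.05 equiv), THF, –78 °C, 1 h; DMF (1.5 equiv), –78 °C; 1 M HCl quench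
Reagents that add atoms: N,N-dimethylformamide, CN(C)C=O; lithium diisopropylamide, [Li]N(C(C)C)C(C)C (lithium of 2 and 3 only)
Why: Directed ortho-lithiation followed by formylation with DMF. The two equivalent C–H bonds of 1 that lie between F and Br are the most acidic, since fluorine is the strongest ortho-acidifying halogen, so the mirror symmetry of 1 leaves a single product. At –78 °C aryne formation and halogen migration in 2 are suppressed, and 3 keeps the aldehyde masked until the acid quench.

Step 2
Reactants: 4 2,4-dibromo-6-fluorobenzaldehyde
Product: 5 2-azido-4,6-dibromobenzaldehyde
Conditions: NaN3 (1.05 equiv), DMSO, 20–40 °C, dark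
Reagents that add atoms: sodium azide, [Na+].[N-]=[N+]=[N-]
Why: Nucleophilic aromatic substitution by addition–elimination at the carbon ortho to the formyl group. Addition is rate-limiting and is favoured at the C–F carbon, so fluoride leaves far faster than bromide and one equivalent of azide spares both C–Br bonds. The low temperature keeps the ortho-azido aldehyde from losing N2.

Step 3
Reactants: 5 2-azido-4,6-dibromobenzaldehyde
Product: 6 1-azido-3,5-dibromo-2-(2,2-dibromoethenyl)benzene
Conditions: [Ph3PCHBr2]Br (1.4 equiv), KOtBu (1.3 equiv), THF, 0 °C, 20 min; then 5, 0 °C to 20 °C, dark
Reagents that add atoms: (dibromomethyl)triphenylphosphonium bromide, BrC(Br)[P+](c1ccccc1)(c1ccccc1)c1ccccc1.[Br-]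
Why: Wittig dibromomethylenation (Ramirez/Corey–Fuchs olefination) with the ylide preformed from the isolated phosphonium salt, so no free PPh3 is present to attack the azide in a Staudinger reaction. The base is kept below the amount of salt so that 6 is not dehydrobrominated to a bromoalkyne. The non-enolisable, electron-poor aldehyde 5 is a fast acceptor, and the alkene carries two identical groups at its terminus, so no alkene geometry has to be set.

Step 4
Reactants: 6 1-azido-3,5-dibromo-2-(2,2-dibromoethenyl)benzene
Product: 9 2,3,4,6-tetrabromo-1H-indole, via 2,2,4,6-tetrabromo-2H-indole 7 (not isolated), via 2,3,4,6-tetrabromo-3H-indole 8 (not isolated)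
Conditions: Rh2(esp)2 (5 mol %; esp = α,α,α',α'-tetramethyl-1,3-benzenedipropionate), powdered 4 Å MS, 1,2-dichloroethane (0.05 M), 70 °C, dark
Reagents that add atoms: none
Why: Proposed new method: Rh2(esp)2, a dimer of divalent rhodium, binds the internal azide nitrogen of 6 and expels N2 to give an electrophilic rhodium nitrene, which closes N1–C2 by a 4π-electron, five-atom electrocyclisation over N1–C7a–C3a–C3–C2 (formally a 5-endo-trig attack of the alkene terminus on nitrogen) and gives the o-quinoid 7, free or still held by rhodium at N1, with a geminal CBr2 at C2. In 7 the positive character lies on benzylic C3, so one C2 bromine bridges to it as a bromiranium ion and opens toward C2, where N1 carries the charge; this 1,2-shift (a [1,5] shift in the neutral 2H-indole) restores the benzene ring in 8, and the move of hydrogen from C3 to N1 then aromatises the pyrrole ring to 9. The closest known reaction type is the thermal or rhodium-carboxylate-catalysed conversion of β,β-disubstituted 2-azidostyrenes (and, in the Cadogan–Sundberg variant, 2-nitrostyrenes) into 2,3-disubstituted indoles by cyclisation and 1,2-migration of aryl, alkyl, acyl, sulfonyl or nitro groups; bromine as the migrating group is the extension, supported by the known 1,2-halogen shifts through bridged halonium ions in metal-catalysed cycloisomerisations of haloallenes and haloalkynes. No choice between migrating groups is needed, because C2 of 7 bears two bromines and no hydrogen, so only bromine can move. The likely leaks converge on the same product: a shift to N1 would give an N-bromoindole, and heterolytic release of Br+ would leave an aromatic 2-bromoindolide, and both return bromine to C3, the most nucleophilic site present in an inert chlorinated solvent. Regiochemistry is secured by the substrate, since only C2 lies within five-ring reach of N1, C4–Br is larger than the azide nitrogen and so turns the bulky CBr2 terminus toward the azide side while only C3–H faces C4–Br, and the peri contact is first met in 8, where C3 is sp3 and its bromine stands out of the ring plane. Chemoselectivity follows from the absence of any reductant, low-valent metal or external halogen source, so all four C–Br bonds are conserved and only N2 is lost. No stereocentre has to be controlled, because C3 of 8 is a transient racemic centre that disappears on tautomerisation.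

## Compound list

1 | 1,3-dibromo-5-fluorobenzene | Fc1cc(Br)cc(Br)c1 | starting material
2 | (2,4-dibromo-6-fluorophenyl)lithium | [Li]c1c(F)cc(Br)cc1Br | intermediate
3 | lithium (2,4-dibromo-6-fluorophenyl)(dimethylamino)methanolate (racemic) | [Li]OC(N(C)C)c1c(F)cc(Br)cc1Br | intermediate
4 | 2,4-dibromo-6-fluorobenzaldehyde | O=Cc1c(F)cc(Br)cc1Br | intermediate
5 | 2-azido-4,6-dibromobenzaldehyde | O=Cc1c(Br)cc(Br)cc1N=[N+]=[N-] | intermediate
6 | 1-azido-3,5-dibromo-2-(2,2-dibromoethenyl)benzene | BrC(Br)=Cc1c(Br)cc(Br)cc1N=[N+]=[N-] | intermediate
7 | 2,2,4,6-tetrabromo-2H-indole | BrC1(Br)C=C2C(Br)=CC(Br)=CC2=N1 | intermediate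
8 | 2,3,4,6-tetrabromo-3H-indole (racemic) | BrC1C(Br)=Nc2cc(Br)cc(Br)c12 | intermediate
9 | 2,3,4,6-tetrabromo-1H-indole | Brc1cc(Br)c2c(Br)c(Br)[nH]c2c1 | target

## Step count and least certain steps

Total step count: 4. Longest linear sequence: 4.

**Step 4 (key step, proposed new method).**
- What may go wrong: bromine may escape from the 2H-indole stage to the medium, as Br+ or as a bromine atom, faster than it shifts within the molecule. That would cause net loss of one bromine and halogen scrambling. The electron-poor, twisted alkene may also capture the nitrene too slowly, so that hydrogen abstraction or azo coupling of the nitrene takes over.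
- Fallback (known chemistry, from 6, returning at 9): Staudinger reduction of 6 (PPh3, THF/H2O, 20–40 °C) should give 3,5-dibromo-2-(2,2-dibromoethenyl)aniline F1. Intramolecular C–N coupling of Buchwald–Hartwig type follows, at the vinyl C–Br bond cis to the ring, with Pd(PtBu3)2 and K2CO3 in toluene at 100 °C. This is a zerovalent palladium complex whose oxidative addition into aryl bromides is reversible, so the aryl bromides should be spared, and the coupling should give 2,4,6-tribromo-1H-indole F2. Bromination of F2 at C3 with N-bromosuccinimide (DMF, 0 °C) leads to 9.

**Step 3.**
- What may go wrong: the ylide, or phosphine set free from it, may attack the azide in a Staudinger-type process. Addition to the doubly ortho-substituted aldehyde may be slow. Residual base may dehydrobrominate the product.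
- Fallback (no phosphorus, from 5, returning at 6): condensation of 5 with N2H4·H2O (EtOH, 0–20 °C) should give (E)-[(2-azido-4,6-dibromophenyl)methylidene]hydrazine F3. The copper-catalysed olefination of N-unsubstituted hydrazones with polyhaloalkanes (CBr4, CuCl 10 mol %, aqueous NH3, DMSO, 20 °C) should then convert F3 into 6 with loss of N2.

**Step 2.**
- What may go wrong: a second substitution may occur at the C–Br positions ortho and para to the formyl group. Thermal loss of N2 may occur, with closure of the azide nitrogen onto the formyl oxygen, if heating is needed to reach conversion.
- Fallback (nitrogen enters as an amine and the azide is made cold, from 4, returning at 5): addition–elimination of 4 with NH3 (DMSO, sealed vessel, 60–80 °C, then aqueous hydrolysis of any imine) should give 2-amino-4,6-dibromobenzaldehyde F4. Diazotisation (NaNO2, aqueous HCl/AcOH, 0 °C) gives 3,5-dibromo-2-formylbenzenediazonium chloride F5. Treating F5 with NaN3 at 0 °C gives 5 without any heating of the azide.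

## Further compounds

F1 | step 4 | 3,5-dibromo-2-(2,2-dibromoethenyl)aniline | Nc1cc(Br)cc(Br)c1C=C(Br)Br
F2 | step 4 | 2,4,6-tribromo-1H-indole | Brc1cc(Br)c2cc(Br)[nH]c2c1
F3 | step 3 | (E)-[(2-azido-4,6-dibromophenyl)methylidene]hydrazine | N/N=C/c1c(Br)cc(Br)cc1N=[N+]=[N-]
F4 | step 2 | 2-amino-4,6-dibromobenzaldehyde | Nc1cc(Br)cc(Br)c1C=O
F5 | step 2 | 3,5-dibromo-2-formylbenzenediazonium chloride | O=Cc1c(Br)cc(Br)cc1[N+]#N.[Cl-]
A1 | alternative 1 | 4,6-dibromo-1H-indole | Brc1cc(Br)c2cc[nH]c2c1
A2 | alternative 1 | 3,4,6-tribromo-1H-indole | Brc1cc(Br)c2c(Br)c[nH]c2c1
A3 | alternative 2 | 3,5-dibromo-2-(bromoethynyl)aniline | Nc1cc(Br)cc(Br)c1C#CBr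
A4 | alternative 3 | 3,5-dibromoaniline | Nc1cc(Br)cc(Br)c1
A5 | alternative 3 | (E)-N-(3,5-dibromophenyl)-2-(hydroxyimino)acetamide | O/N=C/C(=O)Nc1cc(Br)cc(Br)c1
A6 | alternative 3 | 4,6-dibromoisatin (4,6-dibromo-1H-indole-2,3-dione) | O=C1Nc2cc(Br)cc(Br)c2C1=O
A7 | alternative 3 | 4,6-dibromooxindole (4,6-dibromo-1,3-dihydro-2H-indol-2-one) | O=C1Cc2c(Br)cc(Br)cc2N1
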